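The closed, stirred vessel takes up Z as dissolved J, and X spends J on E to give D.

    Z ⇌ J, rate k1*(csat - [J]) (k1 = 0.823 h⁻¹, csat = 200 mM)
    E + J + X → X + D (k2 = 296 L² mol⁻² h⁻¹)
    E + X ⇌ E.X, settled at all times (K3 = 12 L mol⁻¹)

E 1.5 M; Z 200 mM (held); X 2 mol%; time 8.0 h

- at the start none of J is dissolved
- run time (flask): 8.0 h

- how much D there is at 8.0 h, in percent of the E charged
- the change that raises the amount of D at 8.0 h, in percent of the E charged most ("none" if none brings more than 2 percentage points) (summer / spring / noon / none)
- amount of D at 8.0 h, in percent of the E charged, after spring

- summer: doubling the saturation concentration of Z, all else as stated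
- spring: doubling the amount of X, all else as stated
- noon: doubling the transfer coefficient of step 1, all else as stated

Where does X stand in the flask? At the start, the balance constant times [E] is 18, so nearly all of X is parked as E.X. The second step is thus pseudo-first-order in J, and its constant comes to 0.701 h⁻¹: this is the gas-use constant, the second step's rate constant times [E] times free X.

Does transfer or use hold J down? The ratio of use to transfer is 0.852, so both count, and J levels off at a share 54.0% of saturation after a lag of 0.656 h.

What does that make by the asked time? The flask gains a fraction 0.0505 h⁻¹ of the charge per hour, which gives 37.1%. E then averages 81.5% of its charge, the constant becomes 0.693 h⁻¹, and a second round gives 36.8%.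

First rounds for the changes give 74.1% for summer, 52.2% for spring and 49.6% for noon, so summer leads. With the constant at 1.38 h⁻¹, spring's second round gives 51.8%.

The forecast gave 36.7% (35% to 38.5%), summer, and 51.7% (49.5% to 54%) after spring, on the ground that “the two resistances are in series”.

The flask gives 36.7%, 51.6% after spring, and summer as best, with gains of 35 percentage points for summer, 15 points for spring and 12 points for noon.

In the flask J is made 1.00 times as fast as it is used at 8.00 h. The gas-use constant from the E left then, 0.679 h⁻¹, puts J at 0.110 M, against a reading of 0.109 M.

In a neighbour flask with 0.60 M of E, X still at the same mol% and the time held, the gas-use constant is 0.260 h⁻¹, and the first round gives 46.6%. The second round in that neighbour flask, at 0.251 h⁻¹, gives 45.3%; the simulated neighbour flask reaches 45.0%.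

(The rate constants were set for the occasion; the rest is arithmetic.)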